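**Plan**

1. Retrosynthesis: the C8 methacrylate and C3 acetate come off first. The lactone and the second seven-membered ring (O5, C5–C10) are cut together at C6–C7 (allylsilane onto aldehyde). The oxepane (O5, C10, C1, C2, C3, C4, C5) is cut at O5–C10 and C3–C4, giving a diazo keto ester (C15, C4, C5, C6) and a 1-silyl-1,3-diene (C3, C2, C1, C10 with the C9–C7 chain).
2. Enabling feature: in the oxepane, O5 sits on C5 (which carries C6) and C4 carries the one-carbon branch C15. At the oxidation level O5–C5=C4–C15(=O) with a C1=C2 bond, this ring is a 2,5-dihydrooxepine vinylogous carbonate, the retro-Claisen isomer of a cis-acyl vinylcyclopropane that a carbenoid and a diene give in one operation.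
3. Forward order: side chain and diene (steps 3–6); oxepine ring by the (4+3) event (step 8); removal of the helpers C1=C2, C4=C5, the C15 ester and silicon on C3 (steps 9–12); carbocycle plus lactone in one closure (step 16); the two esters (steps 18–20).
4. Stereochemistry: C3 from the chiral dirhodium catalyst, C10 from C3 through the sigmatropic shift; C4 by hydrogenation anti to silicon; C5 by equilibration of the C6 aldehyde; C6 and C7 by chelate and allylic-strain control in the ring closure; C8 from (S)-benzyl glycidyl ether, inverted at the end by Mitsunobu esterification.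
5. Remark: in the given (5R,10R) configuration the ether oxygen leaves the ten-membered carbocycle from opposite faces at C5 and C10 (trans-bridged, in,out 11-oxabicyclo[4.4.1]undecane, H-5 inside). C5 is therefore fixed before the second ring is closed.
6. Catalyst choice: the ligand enantiomer of the dirhodium catalyst is chosen to give the C3 configuration drawn; the sense of induction is to be established in a model reaction.

Key step: step 8

Numbering: locants are those of the germacrane skeleton. Ring carbons are C1–C10; C10 bears methyl C14 and the ether oxygen O5 (bonded to C5 and C10); C4 bears C15; the lactone is O6–C12(=O)–C11(=C13)–C7. The target is (3R,4R,5R,6R,7R,8R,10R).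

**Route**

Step 1
Reactants: 1 (tert-butyldimethylsilyloxy)acetaldehyde; 2 ethyl diazoacetate
Product: 3 ethyl 4-(tert-butyldimethylsilyloxy)-2-diazo-3-hydroxybutanoate (racemic carbinol)
Conditions: DBU (10 mol %), MeCN, 0 °C → rt
Reagents that add atoms: none
Why: Base-catalysed aldol-type addition of the diazoacetate carbon to the aldehyde; the new carbinol centre is racemic and is removed by oxidation in step 2.

Step 2
Reactants: 3 ethyl 4-(tert-butyldimethylsilyloxy)-2-diazo-3-hydroxybutanoate
Product: 4 ethyl 4-(tert-butyldimethylsilyloxy)-2-diazo-3-oxobutanoate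
Conditions: Dess–Martin periodinane, CH2Cl2, 0 °C → rt
Reagents that add atoms: none
Why: Dess–Martin oxidation of the α-diazo-β-hydroxy ester to the acceptor/acceptor diazo keto ester, which leaves the diazo group and the silyl ether untouched.

Step 3
Reactants: 5 (S)-benzyl glycidyl ether
Product: 6 (S)-1-(benzyloxy)pent-4-yn-2-ol
Conditions: LiC≡CH·H2NCH2CH2NH2, DMSO, rt; aqueous work-up
Reagents that add atoms: lithium acetylide–ethylenediamine complex [Li+].[C-]#C.NCCN
Why: SN2 opening at the terminal epoxide carbon by the acetylide keeps the C8 stereocentre, which is deliberately (S), the epimer of what the target needs, for the reason given at step 16.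

Step 4
Reactants: 6 (S)-1-(benzyloxy)pent-4-yn-2-ol
Product: 7 (S)-1-(benzyloxy)-2-(tert-butyldimethylsilyloxy)pent-4-yne
Conditions: TBSCl, imidazole, DMF, rt
Reagents that add atoms: tert-butyldimethylsilyl chloride CC(C)(C)[Si](C)(C)Cl
Why: Standard silylation of the secondary alcohol, needed because a free hydroxyl would react with the carbenoid in step 8 and be oxidised later.

Step 5
Reactants: 7 (S)-1-(benzyloxy)-2-(tert-butyldimethylsilyloxy)pent-4-yne
Product: 8 (S,E)-1-(benzyloxy)-2-(tert-butyldimethylsilyloxy)-5-iodo-4-methylpent-4-ene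
Conditions: Me3Al, Cp2ZrCl2 (0.2 equiv), CH2Cl2, 0 °C → rt; then I2, THF, −30 °C
Reagents that add atoms: trimethylaluminium C[Al](C)C; iodine II
Why: Negishi zirconium-catalysed syn-carboalumination puts methyl on the internal alkyne carbon (C10) and aluminium on C1, and iodinolysis with retention gives the (E)-iodide that fixes the C1=C10 geometry.

Step 6
Reactants: 8 (S,E)-1-(benzyloxy)-2-(tert-butyldimethylsilyloxy)-5-iodo-4-methylpent-4-ene; 9 dimethylphenylvinylsilane
Product: 10 (S,4E,6E)-1-(benzyloxy)-2-(tert-butyldimethylsilyloxy)-4-methyl-7-(dimethylphenylsilyl)hepta-4,6-diene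
Conditions: Pd(OAc)2 (5 mol %), AgOAc, DMF, 50 °C
Reagents that add atoms: none
Why: Heck vinylation at the unsubstituted terminus of the vinylsilane with syn-β-hydride elimination gives the (E)-vinylsilane and keeps the iodide geometry, the silver salt taking up iodide and suppressing desilylation; silicon on C3 is the masked C3 oxygen and the steric control element for steps 8 and 9.

Step 7
Reactants: 11 methyl (triphenylphosphoranylidene)acetate; 12 (iodomethyl)trimethylsilane
Product: 14 methyl 2-(triphenylphosphoranylidene)-3-(trimethylsilyl)propanoate, via phosphonium iodide 13 (not isolated)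
Conditions: toluene, 90 °C; then aq. NaOH, CH2Cl2, rt
Reagents that add atoms: none
Why: C-alkylation of the stabilised ylide followed by deprotonation of the phosphonium salt gives the Wittig reagent that later delivers C11, C12, C13 and the allylsilane in one step.

Step 8
Reactants: 10 (S,4E,6E)-1-(benzyloxy)-2-(tert-butyldimethylsilyloxy)-4-methyl-7-(dimethylphenylsilyl)hepta-4,6-diene; 4 ethyl 4-(tert-butyldimethylsilyloxy)-2-diazo-3-oxobutanoate
Product: 16 2,5-dihydrooxepine (C10 methyl and side chain; C1=C2; C3 SiMe2Ph cis to the side chain; C4 CO2Et; C4=C5; C5 CH2OTBS), via vinylcyclopropane 15 (not isolated)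
Conditions: Rh2(PTTL)4 (dirhodium tetrakis[N-phthaloyl-tert-leucinate], 1 mol %) of the enantiomeric series that gives the R configuration at C3 of 16, 4 added over 6 h to 10 in hexane–PhCF3, rt; then toluene, 80 °C
Reagents that add atoms: none
Why: The rhodium carbenoid from 4 adds to the silyl-bearing terminus of the diene (the end that leaves a tertiary allylic, β-silyl-stabilised positive charge) and closes to vinylcyclopropane 15, which forms C3–C4; the ketone carbonyl cis to the vinyl group then undergoes a concerted retro-Claisen ([3,3]-sigmatropic) shift through a boat transition state that breaks C2–C4 and forms O5–C10. The closest known reaction type is the tandem cyclopropanation/retro-Claisen rearrangement (formal (4+3) cycloaddition) of diazo dicarbonyl compounds with 1,3-dienes to 2,5-dihydrooxepines. The three-membered ring closes by (2+1) carbene addition and is opened again, and the seven-membered ring closes by the sigmatropic shift, driven by the push–pull O5–C5=C4–CO2Et unit. C3 is set by the chiral dirhodium catalyst in the cyclopropanation, trans to the vinyl group because the (E)-vinylsilane geometry is retained; C10 is set by suprafacial transfer through the boat, in which the (E)-trisubstituted alkene holds the C9 chain exo and the methyl endo, so that silicon and the C9 chain end cis. The step needs attack at C2=C3 and not at the trisubstituted C1=C10 bond, which the end-on approach to the less substituted terminus should secure, and it needs the sigmatropic shift to outrun ionic opening to a 2-vinyl-2,3-dihydrofuran, which the non-polar medium, the absence of Lewis acid and the moderate temperature should secure.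

Step 9
Reactants: 16 2,5-dihydrooxepine
Product: 17 oxepane (C3 SiMe2Ph, C4 CO2Et cis to silicon, C5 CH2OTBS cis to the ester, C7 free OH; C3, C4, C10 as in 32; C5 and C8 epimeric to 32)
Conditions: H2 (40 bar), Pd(OH)2/C, EtOAc, rt
Reagents that add atoms: none
Why: Heterogeneous syn-hydrogenation of both ring double bonds from the face opposite to the bulky silyl group on the allylic carbon C3 sets C4 (ester cis to silicon) and gives C5 as the cis, kinetic epimer (corrected in step 15), while the benzyl ether is hydrogenolysed and palladium, unlike rhodium, leaves the Si–phenyl group needed in step 10.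

Step 10
Reactants: 17 oxepane with C3 SiMe2Ph
Product: 18 β-hydroxy ester (C3 OH, retention)
Conditions: Hg(OAc)2, AcOOH, AcOH, rt
Reagents that add atoms: peracetic acid CC(=O)OO
Why: Fleming–Tamao oxidation, in which mercuridesilylation of the phenyl group and the peracid-induced 1,2-shift of C3 from silicon to oxygen turn the C–Si bond into the C3–OH bond with retention.

Step 11
Reactants: 18 β-hydroxy ester
Product: 19 triol (C3 OH, C15 OH, C7 OH)
Conditions: LiBH4, THF–MeOH, 0 °C → rt
Reagents that add atoms: none
Why: Chemoselective reduction of the ester to the C15 primary alcohol by LiBH4, which does not touch the silyl ethers.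

Step 12
Reactants: 19 triol
Product: 20 O3/O15 acetonide with free C7 OH
Conditions: Me2C(OMe)2, PPTS (cat.), acetone, rt
Reagents that add atoms: 2,2-dimethoxypropane COC(C)(C)OC
Why: A cyclic acetonide can form only at the 1,3-diol O3/O15 (cis-fused 1,3-dioxane), so the C7 alcohol stays free for step 13 and the two hydroxyls of the final acetate/alcohol pair are protected together.

Step 13
Reactants: 20 acetonide alcohol; 14 methyl 2-(triphenylphosphoranylidene)-3-(trimethylsilyl)propanoate
Product: 22 (Z)-2-(trimethylsilylmethyl)alk-2-enoate (C7=C11; C8 cis to CH2SiMe3), via aldehyde 21 (not isolated)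
Conditions: Dess–Martin periodinane, CH2Cl2, rt; then 14, 40 °C
Reagents that add atoms: none
Why: Dess–Martin oxidation to the α-silyloxy aldehyde and Wittig reaction with the stabilised α-substituted ylide in the same flask give the trisubstituted enoate with C8 trans to the ester, an allylsilane that tolerates the oxidant and base of the next steps.

Step 14
Reactants: 22 allylsilane enoate
Product: 23 C6 primary alcohol
Conditions: HF·pyridine, pyridine, THF, 0 °C
Reagents that add atoms: none
Why: Buffered HF·pyridine at 0 °C cleaves the primary silyl ether much faster than the hindered secondary one at C8 and should not attack the acetonide or the C–Si bond of the electron-poor allylsilane.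

Step 15
Reactants: 23 C6 primary alcohol
Product: 25 C6 aldehyde with C5 as in 32 (formyl trans to the C4 branch), via cis-aldehyde 24 (not isolated)
Conditions: Dess–Martin periodinane, CH2Cl2, rt; then DBU, rt
Reagents that add atoms: none
Why: Oxidation gives the α-alkoxy aldehyde, whose only acidic position is C5 and which carries no β-leaving group, and DBU should equilibrate it through the enolate to the more stable epimer with the formyl group trans to the C4 branch and syn to the C10 methyl, which is the C5 configuration of the target.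

Step 16
Reactants: 25 C6 aldehyde
Product: 27 bicyclic cis-fused α-methylene lactone (C8 OTBS, 8-epi; O3/O15 acetonide), via hydroxy ester 26 (not isolated)
Conditions: SnCl4, CH2Cl2, −78 °C; H2O; then PPTS (cat.), toluene, 40 °C
Reagents that add atoms: none
Why: Intramolecular Hosomi–Sakurai allylation of an ω-formyl 2-(silylmethyl)alkenoate followed by lactonisation forms C6–C7, the trans-bridged carbocycle and the α-methylene lactone: SnCl4 is expected to chelate the aldehyde and ring oxygens so that the tethered nucleophile, which can only arrive gauche to O5, attacks anti to C4 and gives the target C6 carbinol, while allylic 1,3-strain holds H8 in the plane of the (Z)-alkene with C9 on the side of the forming ring so that C7 reacts anti to the silyloxy group, and with (S)-configured C8 both controls meet in the cis-fused lactone of the target.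

Step 17
Reactants: 27 silyl-protected lactone
Product: 28 C8 alcohol (8-epi)
Conditions: HF·pyridine, pyridine, THF, rt
Reagents that add atoms: none
Why: Fluoride cleavage of the remaining secondary silyl ether under pyridine-buffered conditions that should leave the acetonide and the methylene lactone intact.

Step 18
Reactants: 28 C8 alcohol (8-epi)
Product: 29 C8 methacrylate with the C8 configuration of 32
Conditions: methacrylic acid, PPh3, DIAD, toluene, 0 °C → rt
Reagents that add atoms: methacrylic acid C=C(C)C(=O)O
Why: Mitsunobu esterification, in which the alkoxyphosphonium salt of the C8 alcohol is displaced by methacrylate in an SN2 reaction that installs the ester and inverts C8 from S to the R configuration of the target.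

Step 19
Reactants: 29 methacrylate acetonide
Product: 30 C3/C15 diol
Conditions: AcOH–H2O (4:1), 40 °C
Reagents that add atoms: none
Why: Mild acid hydrolysis of the isopropylidene acetal, which spares the methacrylate and the lactone.

Step 20
Reactants: 30 C3/C15 diol
Product: 32 target, via cyclic orthoacetate 31 (not isolated)
Conditions: MeC(OMe)3, PPTS (cat.), CH2Cl2, rt; then AcOH–H2O (4:1), rt
Reagents that add atoms: trimethyl orthoacetate CC(OC)(OC)OC; water O
Why: Orthoester route to the monoacetate, in which the 1,3-diol forms the cyclic methyl orthoacetate and its hydrolysis through the dioxan-2-ylium ion and the hemiorthoester expels the less hindered primary oxygen, leaving the acetyl group on O3 and the C15 hydroxyl free.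

**Compound list**

1 | (tert-butyldimethylsilyloxy)acetaldehyde | O=CCO[Si](C)(C)C(C)(C)C | starting material
2 | ethyl diazoacetate | CCOC(=O)C=[N+]=[N-] | starting material
3 | ethyl 4-(tert-butyldimethylsilyloxy)-2-diazo-3-hydroxybutanoate (racemic) | CCOC(=O)C(=[N+]=[N-])C(O)CO[Si](C)(C)C(C)(C)C | intermediate
4 | ethyl 4-(tert-butyldimethylsilyloxy)-2-diazo-3-oxobutanoate | CCOC(=O)C(=[N+]=[N-])C(=O)CO[Si](C)(C)C(C)(C)C | intermediate
5 | (S)-benzyl glycidyl ether | C1[C@H](O1)COCc2ccccc2 | starting material
6 | (S)-1-(benzyloxy)pent-4-yn-2-ol | C#CC[C@H](O)COCc1ccccc1 | intermediate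
7 | (S)-1-(benzyloxy)-2-(tert-butyldimethylsilyloxy)pent-4-yne | C#CC[C@H](O[Si](C)(C)C(C)(C)C)COCc1ccccc1 | intermediate
8 | (S,E)-1-(benzyloxy)-2-(tert-butyldimethylsilyloxy)-5-iodo-4-methylpent-4-ene | I/C=C(\C)C[C@H](O[Si](C)(C)C(C)(C)C)COCc1ccccc1 | intermediate
9 | dimethylphenylvinylsilane | C=C[Si](C)(C)c1ccccc1 | starting material
10 | (S,4E,6E)-1-(benzyloxy)-2-(tert-butyldimethylsilyloxy)-4-methyl-7-(dimethylphenylsilyl)hepta-4,6-diene | C[Si](C)(c1ccccc1)/C=C/C=C(\C)C[C@H](O[Si](C)(C)C(C)(C)C)COCc1ccccc1 | intermediate
11 | methyl (triphenylphosphoranylidene)acetate | COC(=O)C=P(c1ccccc1)(c1ccccc1)c1ccccc1 | starting material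
12 | (iodomethyl)trimethylsilane | C[Si](C)(C)CI | starting material
13 | [1-methoxy-1-oxo-3-(trimethylsilyl)propan-2-yl]triphenylphosphonium iodide | COC(=O)C(C[Si](C)(C)C)[P+](c1ccccc1)(c1ccccc1)c1ccccc1.[I-] | intermediate
14 | methyl 2-(triphenylphosphoranylidene)-3-(trimethylsilyl)propanoate | COC(=O)C(C[Si](C)(C)C)=P(c1ccccc1)(c1ccccc1)c1ccccc1 | intermediate
15 | vinylcyclopropane: ethyl 1-[(tert-butyldimethylsilyloxy)acetyl]-2-(dimethylphenylsilyl)-3-[(E)-alkenyl]cyclopropane-1-carboxylate, silyl trans and ketone cis to the alkenyl group | CCOC(=O)[C@]1(C(=O)CO[Si](C)(C)C(C)(C)C)[C@H]([Si](C)(C)c2ccccc2)[C@H]1/C=C(\C)C[C@H](O[Si](C)(C)C(C)(C)C)COCc1ccccc1 | intermediate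
16 | 2,5-dihydrooxepine: C10 (methyl; CH2–CH(OTBS)–CH2OBn), C1=C2, C3 (SiMe2Ph, cis to the C10 side chain), C4 (CO2Et)=C5 (CH2OTBS) | C[C@]1(C[C@H](O[Si](C)(C)C(C)(C)C)COCc2ccccc2)C=C[C@@H]([Si](C)(C)c2ccccc2)C(C(=O)OCC)=C(CO[Si](C)(C)C(C)(C)C)O1 | intermediate
17 | oxepane: C3 SiMe2Ph, C4 CO2Et and C5 CH2OTBS all cis, C7 OH, C8 OTBS (C5 and C8 epimeric to 32) | C[C@]1(C[C@H](O[Si](C)(C)C(C)(C)C)CO)CC[C@@H]([Si](C)(C)c2ccccc2)[C@@H](C(=O)OCC)[C@@H](CO[Si](C)(C)C(C)(C)C)O1 | intermediate
18 | β-hydroxy ester: as 17 with C3 OH in place of silicon | C[C@]1(C[C@H](O[Si](C)(C)C(C)(C)C)CO)CC[C@@H](O)[C@@H](C(=O)OCC)[C@@H](CO[Si](C)(C)C(C)(C)C)O1 | intermediate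
19 | triol: C3 OH, C15 OH, C7 OH; C6 and C8 silyl ethers | C[C@]1(C[C@H](O[Si](C)(C)C(C)(C)C)CO)CC[C@@H](O)[C@@H](CO)[C@@H](CO[Si](C)(C)C(C)(C)C)O1 | intermediate
20 | O3/O15 acetonide with free C7 OH | C[C@]1(C[C@H](O[Si](C)(C)C(C)(C)C)CO)CC[C@H]2OC(C)(C)OC[C@H]2[C@@H](CO[Si](C)(C)C(C)(C)C)O1 | intermediate
21 | C7 aldehyde of 20 | C[C@]1(C[C@H](O[Si](C)(C)C(C)(C)C)C=O)CC[C@H]2OC(C)(C)OC[C@H]2[C@@H](CO[Si](C)(C)C(C)(C)C)O1 | intermediate
22 | methyl (Z)-2-(trimethylsilylmethyl)alk-2-enoate (C7=C11, C8 cis to CH2SiMe3) | C[C@]1(C[C@H](O[Si](C)(C)C(C)(C)C)/C=C(\C[Si](C)(C)C)C(=O)OC)CC[C@H]2OC(C)(C)OC[C@H]2[C@@H](CO[Si](C)(C)C(C)(C)C)O1 | intermediate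
23 | C6 primary alcohol of 22 | C[C@]1(C[C@H](O[Si](C)(C)C(C)(C)C)/C=C(\C[Si](C)(C)C)C(=O)OC)CC[C@H]2OC(C)(C)OC[C@H]2[C@@H](CO)O1 | intermediate
24 | C6 aldehyde, formyl cis to the C4 branch (5-epi) | C[C@]1(C[C@H](O[Si](C)(C)C(C)(C)C)/C=C(\C[Si](C)(C)C)C(=O)OC)CC[C@H]2OC(C)(C)OC[C@H]2[C@@H](C=O)O1 | intermediate
25 | C6 aldehyde, formyl trans to the C4 branch (C5 as in 32) | C[C@]1(C[C@H](O[Si](C)(C)C(C)(C)C)/C=C(\C[Si](C)(C)C)C(=O)OC)CC[C@H]2OC(C)(C)OC[C@H]2[C@H](C=O)O1 | intermediate
26 | bicyclic hydroxy ester: C6 OH, C7 bearing C(=CH2)CO2Me, C8 OTBS | COC(=O)C(=C)[C@@H]1[C@@H](O[Si](C)(C)C(C)(C)C)C[C@@]2(C)CC[C@H]3OC(C)(C)OC[C@H]3[C@@H](O2)[C@@H]1O | intermediate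
27 | bicyclic cis-fused α-methylene lactone, C8 OTBS (8-epi), O3/O15 acetonide | CC(C)(C)[Si](C)(C)O[C@H]1C[C@@]2(C)CC[C@H]3OC(C)(C)OC[C@H]3[C@@H](O2)[C@@H]2OC(=O)C(=C)[C@@H]21 | intermediate
28 | C8 alcohol (8-epi) of 27 | O[C@H]1C[C@@]2(C)CC[C@H]3OC(C)(C)OC[C@H]3[C@@H](O2)[C@@H]2OC(=O)C(=C)[C@@H]21 | intermediate
29 | C8 methacrylate (C8 as in 32), O3/O15 acetonide | C=C(C)C(=O)O[C@@H]1C[C@@]2(C)CC[C@H]3OC(C)(C)OC[C@H]3[C@@H](O2)[C@@H]2OC(=O)C(=C)[C@@H]21 | intermediate
30 | C3/C15 diol | C=C(C)C(=O)O[C@@H]1C[C@@]2(C)CC[C@@H](O)[C@@H](CO)[C@@H](O2)[C@@H]2OC(=O)C(=C)[C@@H]21 | intermediate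
31 | cyclic methyl orthoacetate of 30 (orthoester carbon as a mixture) | C=C(C)C(=O)O[C@@H]1C[C@@]2(C)CC[C@H]3OC(C)(OC)OC[C@H]3[C@@H](O2)[C@@H]2OC(=O)C(=C)[C@@H]21 | intermediate
32 | CNP0602302.1, (3R,4R,5R,6R,7R,8R,10R)-3-acetoxy-15-hydroxy-8-methacryloyloxy-5,10-epoxygermacr-11(13)-en-6,12-olide | C=C(C)C(=O)O[C@@H]1C[C@@]2(C)CC[C@@H](OC(C)=O)[C@@H](CO)[C@@H](O2)[C@@H]2OC(=O)C(=C)[C@@H]21 | target

**Summary**

Total step count: 20. Longest linear sequence: 17 steps (steps 3–6 and 8–20).

Steps most likely to fail:

Step 8. The carbene transfer may lose site and face selectivity (attack at the trisubstituted C1=C10 bond, ylide formation at the silyl ether oxygen, weak induction by the catalyst), and the donor–acceptor cyclopropane may open ionically to a 2-vinyl-2,3-dihydrofuran before the sigmatropic shift. The fallback gives up the diazo compound, the chiral catalyst and the one-pot cascade; it sets out from 1, 2 and 10 and comes back at 16. SnCl2-catalysed Roskamp homologation of 1 with 2 gives ethyl 4-(tert-butyldimethylsilyloxy)-3-oxobutanoate F1. PhI(OAc)2 and KOH in MeOH convert it into its phenyliodonium ylide F2. Cu(acac)2-catalysed transfer of the dicarbonyl carbene from F2 to 10 at rt gives vinylcyclopropane 15 as two diastereomers (C3 against the resident C8 centre), which are separated by chromatography instead of being controlled by a catalyst. The correct isomer is then rearranged on its own in heptane at 80 °C to 16.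

Step 16. The ring may fail to close onto the trans-disposed arms (protodesilylation or oligomerisation instead of cyclisation), or it may close through a non-chelated transition state with the wrong face selectivity at C6 and C7. The fallback uses an allylzinc reagent with a closed six-membered transition state; it sets out from 20 and comes back at 27. Dess–Martin oxidation of 20 and reaction of the aldehyde with methyl acrylate and DABCO give the Morita–Baylis–Hillman adduct F3. HF·pyridine frees the C6 alcohol to give diol F4. TEMPO/PhI(OAc)2 oxidises only the primary alcohol and DBU equilibrates C5, giving hydroxy aldehyde F5. NBS/Me2S converts the allylic alcohol with transposition into (Z)-allylic bromide F6. Zinc dust in THF–aq. NH4Cl closes the ring through a chair-like allylzinc transition state, and lactonisation of 26 gives 27.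

Step 18. Elimination toward C7=C8 or C8=C9 may outrun substitution at the hindered carbinol, and the phosphine may add to the α-methylene lactone. The fallback inverts C8 by oxidation and reagent-controlled reduction; it sets out from 28 and comes back at 29. Dess–Martin oxidation of 28 gives C8 ketone F7, which is kept free of base because C7 is then α to the ketone and allylic. Corey–Bakshi–Shibata reduction with (S)-2-methyl-CBS-oxazaborolidine and catecholborane at −78 °C gives the (8R)-alcohol F8. Methacrylic anhydride, Et3N and DMAP give 29.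

**Further compounds**

F1 | step 8 | ethyl 4-(tert-butyldimethylsilyloxy)-3-oxobutanoate | CCOC(=O)CC(=O)CO[Si](C)(C)C(C)(C)C
F2 | step 8 | phenyliodonium ylide of F1 | CCOC(=O)[C-]([I+]c1ccccc1)C(=O)CO[Si](C)(C)C(C)(C)C
F3 | step 16 | Morita–Baylis–Hillman adduct at C7 (carbinol mixture), C6 OTBS | C[C@]1(C[C@H](O[Si](C)(C)C(C)(C)C)C(O)C(=C)C(=O)OC)CC[C@H]2OC(C)(C)OC[C@H]2[C@@H](CO[Si](C)(C)C(C)(C)C)O1
F4 | step 16 | diol: C6 OH and C7 OH | C[C@]1(C[C@H](O[Si](C)(C)C(C)(C)C)C(O)C(=C)C(=O)OC)CC[C@H]2OC(C)(C)OC[C@H]2[C@@H](CO)O1
F5 | step 16 | hydroxy aldehyde: C6 aldehyde with C5 as in 32, C7 OH | C[C@]1(C[C@H](O[Si](C)(C)C(C)(C)C)C(O)C(=C)C(=O)OC)CC[C@H]2OC(C)(C)OC[C@H]2[C@H](C=O)O1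
F6 | step 16 | methyl (Z)-2-(bromomethyl)alk-2-enoate with C6 aldehyde | C[C@]1(C[C@H](O[Si](C)(C)C(C)(C)C)/C=C(\CBr)C(=O)OC)CC[C@H]2OC(C)(C)OC[C@H]2[C@H](C=O)O1
F7 | step 18 | C8 ketone | O=C1C[C@@]2(C)CC[C@H]3OC(C)(C)OC[C@H]3[C@@H](O2)[C@@H]2OC(=O)C(=C)[C@@H]21
F8 | step 18 | (8R)-alcohol, C8 as in 32 | O[C@@H]1C[C@@]2(C)CC[C@H]3OC(C)(C)OC[C@H]3[C@@H](O2)[C@@H]2OC(=O)C(=C)[C@@H]21
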